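**Conventions.** Compounds are numbered 1–26 in the order of the step list. Locants C2, C3, C4, C4a, C5–C8, C8a and O1 are those of the chroman; C1''–C4'' are the carbons of the butyl chain on C4. In the open-chain intermediates the diarylheptane is numbered so that heptane C1 is the later C2, C3 the later C4 and C5 the later C2''. MOM = methoxymethyl, TBS = tert-butyldimethylsilyl.

## Analysis of the target

Target 26 is a 2,4-disubstituted chroman (a flavan). Its ring A is substituted at every carbon except C6: the C4 chain sits at C4a, a free hydroxyl at C5, a methoxy group at C7, a 4-hydroxycinnamoyl group at C8 and the ring oxygen at C8a. C2 carries a 4-hydroxyphenyl group and C4 a 2-hydroxy-4-(4-hydroxyphenyl)butyl chain, so C2–C3–C4 and this chain together form a 1,7-diarylheptane. There are three stereocentres: C2 (R), C4 (S) and the carbinol C2'' (R). C2 and C4 are trans on the pyran ring, whereas C4 and C2'' are 1,3-related across an open-chain methylene, so the carbinol needs reagent control. The sensitive groups are the chalcone enone (it excludes hydrogenolysis and closes to a flavanone with any free ortho hydroxyl), the benzylic aryl ether C2–O1 (flanked by a 4-hydroxyphenyl group and an acyl-substituted phenoxide, hence ionisable by acid) and four free phenols. The hard part is ring A. Its three oxygens must end in three different states (free hydroxyl, methyl ether, cyclic ether), and the acyl group must sit at C8 and not at C6, where electrophilic acylation of a 5-hydroxy-7-methoxychroman would be directed by the free hydroxyl. The strategy rests on reading ring A as a C-alkylated cinnamoylphloroglucinol, the Claisen-cyclised form of a polyketide. Read backwards, C8a, C4a, C5, C6 and C7 are C2, C3, C4, C5 and C6 of a 3-alkyl-4-alkoxy-6-(acylmethyl)-2-pyranone, and C8 is the side-chain methylene. In that pyranone the three oxygens are already different (lactone carbonyl, enol ether, ring oxygen) and the acyl position is fixed by the position of the side chain.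

## Retrosynthetic reasoning

**26 ⇒ 24 (protecting groups).** The last operation only unmasks. In 24 the four phenols that are free in the target are acetals and the C2'' carbinol is a silyl ether. Acetals survive the amide bases and the alkoxide that the ring-A construction needs. The silyl ether stays to the very end because a free C2'' hydroxyl could capture an ionised C2 and turn the chroman into a tetrahydropyran.

**24 ⇒ 23 (C7 O–CH3).** The methyl ether is cut next. In 23 the C7 hydroxyl is the only free phenol, so no selectivity is needed. Methylation is placed after ring closure so that the two oxygens ortho to the ketone (C7 and C8a) are told apart by the ring and not by a reagent.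

**23 ⇒ 22 (O1–C2).** The pyran ring is opened at the benzylic C–O bond and not at O1–C8a, because this leaves all three ring-A oxygens on the arene, as the arene synthesis delivers them. In the forward direction C2 is the only carbon that can ionise under mild acid, and the C8a hydroxyl is the only free oxygen that can reach it. Closure is reversible and settles on the 2,4-trans ring. The configuration at this carbon in 22 is therefore irrelevant and need not be controlled earlier.

**22 ⇒ 20 via 21 (C8–C8a, the key disconnection).** The C8–C8a bond is cut and the C7 oxygen is joined to C8a as a lactone, which turns arene 22 into pyranone 20 through the open triketo ester 21. This is the only ring-A bond whose cleavage gives a stable heterocycle with three chemically distinct oxygens and a fixed acyl position. The substitution pattern of the hexasubstituted ring then follows from the constitution of 20, and the complete chalcone arrives with it. The forward reaction must open the lactone with an alkoxide and make the carbanion of the doubly activated methylene attack the resulting ester.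

**20 ⇒ 16 + 19 (side-chain C–C bond).** The bond between the pyranone methylene and the cinnamoyl carbonyl is cut. The 6-methyl group of 16 is its only acidic C–H, and amide 19 acylates without over-addition. The whole cinnamoyl unit thus arrives in one piece, one step before the key step.

**16 ⇒ 15 ⇒ 14 ⇒ 10 + 12 (protection, then C2–aryl).** Removing the silyl group and the O4 acetal leads to 14. Cutting its aryl–carbinol bond gives lactol 10 and Grignard reagent 12, prepared from bromide 11; in the forward direction 10 reacts through its ring-opened bromomagnesium salt 13. The aryl group is placed on an aldehyde carbon because an aldehyde is what the most reliable asymmetric conjugate addition delivers.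

**10 ⇒ 7 + 8 (C4–C4a).** The bond between pyranone C3 and the β-carbon is cut; the adduct is the open-chain aldehyde 9, which closes to 10. Pyranone 8 is nucleophilic at C3. An enal such as 7 is preferred over an aryl enone as the acceptor because secondary-amine iminium catalysis of enals gives dependable face control, whereas aryl ketones form iminium ions poorly. C4 is set here by the catalyst.

**7 ⇒ 6 ⇒ 5 ⇒ 3 ⇒ 2 ⇒ 1 (side-chain fragment).** The enal double bond is cut by cross-metathesis to terminal alkene 6. The allyl–carbinol bond of 5 is cut to aldehyde 3, where a catalytic asymmetric allylation sets C2'' (through stannyl ether 4). Aldehyde 3 comes from 1 by phenol protection (2) and oxidation.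

**19 ⇒ 18 ⇒ 17.** The acyl donor is traced through phenol 18 to acid 17 by amide formation and phenol protection.

## Alternatives that were turned down

**Alternative 1:** The lactone C–O bond of a 4-substituted dihydrocoumarin is traced to a 2-acyl-3-arylcyclobutanone. One phenol of a symmetric 5-methoxyresorcinol unit adds to the strained ketone and the ring bond to the acyl-bearing carbon breaks (retro-Claisen), which gives dihydrocoumarin A1 with C4 in place and the chain as an enone. In its favour, the opening is driven by ring strain, the symmetric arene removes any regiochemical question in the lactonisation, and C4 comes from a small ring whose configuration can be fixed early. On these points it is as strong as or stronger than the chosen route. Against it, A1 lacks the C2 aryl group, both carbinols and the C8 acyl group. The lactone must be arylated and reduced, which sets C2 late under kinetic control, and the enone must be reduced with reagent control and saturated. The cinnamoyl group must then be introduced by electrophilic acylation, where C6, next to the free hydroxyl, competes with C8. The chosen strategy offers instead an acyl position and an oxygen pattern that are fixed by construction, and fewer steps after the key step.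

**Alternative 2:** O1–C8a and the C8–carbonyl bond are cut together. A hindered lithium amide generates the C8–C8a aryne from a haloarene, the tethered C2 alkoxide adds at C8a, and the C8 aryllithium is trapped by a cinnamoyl donor to give the fully silylated target A2. It is stronger than the chosen route on two points: the C2 configuration is carried over unchanged from a carbinol, and two bonds are made in one flask at a late, convergent stage. Against it, the precursor is a densely substituted haloarene that needs a long preparation. The aryne must also form in one regiochemical sense, and the aryllithium must acylate 1,2 on an enone-type donor in competition with protonation by the amine and with conjugate addition. The risk therefore sits in a crowded step with several competing paths. The chosen strategy offers instead a ring A built from a cheap pyranone without cryogenic aryne chemistry, and a C2 centre set by an equilibration that favours the target.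

**Alternative 3:** Three ring-A bonds are cut at once. Photolysis of a dihydropyranyl diazoketone gives a vinylketene by Wolff rearrangement, which combines with an alkynyl methyl ether by [2+2] addition, four-electron ring opening and six-electron closure to phenol A3. It is stronger than the chosen route in that C2 and C4 are set on a saturated ring by cyclic stereocontrol before the arene exists. It is equal in that C5–OH and C7–OMe arrive already differentiated. Against it, A3 has no substituent at C8. The cinnamoyl group would have to be placed there against the chelation-favoured C6 position, which is the same weakness as in Alternative 1. In addition the diazoketone on an enol ether carbon and the volatile alkyne partner cost steps and handling. The chosen strategy offers instead a ring closure that brings the C8 acyl group with it.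

Key step: step 13

Remark: compounds 14–16 and 20–22 are carried as both epimers at the benzylic carbinol carbon (the later C2), because step 14 ionises this centre and sets it under thermodynamic control; their SMILES leave it undefined.

## Steps

Step 1
Reactants: 1 3-(4-hydroxyphenyl)propan-1-ol
Product: 2 3-[4-(methoxymethoxy)phenyl]propan-1-ol
Conditions: MOMCl (1.1 equiv), K2CO3, acetone, 0 °C → rt
Reagents that add atoms: chloromethyl methyl ether, COCCl
Why: Williamson-type O-alkylation; K2CO3 deprotonates only the phenol, so the acetal goes selectively onto the aryl oxygen.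

Step 2
Reactants: 2 3-[4-(methoxymethoxy)phenyl]propan-1-ol
Product: 3 3-[4-(methoxymethoxy)phenyl]propanal
Conditions: TEMPO (10 mol %), PhI(OAc)2 (1.1 equiv), CH2Cl2, rt
Reagents that add atoms: none
Why: Oxoammonium (TEMPO) oxidation of a primary alcohol stops at the aldehyde under anhydrous conditions, and the aryl acetal is inert.

Step 3
Reactants: 3 3-[4-(methoxymethoxy)phenyl]propanal
Product: 5 (3R)-1-[4-(methoxymethoxy)phenyl]hex-5-en-3-ol, via stannyl ether 4 (not isolated)
Conditions: (S)-BINOL (20 mol %), Ti(OiPr)4 (10 mol %), 4 Å MS, CH2Cl2; allyltributylstannane, −20 °C; aq. NaHCO3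
Reagents that add atoms: allyltributylstannane, C=CC[Sn](CCCC)(CCCC)CCCC
Why: Keck asymmetric allylation; the catalyst formed from (S)-BINOL and Ti(OiPr)4 should deliver the allyl group to the Si face of 3, which sets the carbinol (the later C2'') as R, and stannyl ether 4 is hydrolysed on work-up.

Step 4
Reactants: 5 (3R)-1-[4-(methoxymethoxy)phenyl]hex-5-en-3-ol
Product: 6 TBS ether of 5
Conditions: TBSCl, imidazole, DMF, rt
Reagents that add atoms: tert-butylchlorodimethylsilane, CC(C)(C)[Si](C)(C)Cl
Why: Standard silylation of a secondary alcohol; this ether must last to the final step because a free C2'' oxygen would compete for the pyranone and later for the C2 cation.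

Step 5
Reactants: 6 TBS ether of 5
Product: 7 (2E,5R)-5-[(tert-butyldimethylsilyl)oxy]-7-[4-(methoxymethoxy)phenyl]hept-2-enal
Conditions: (E)-but-2-enal (5 equiv), second-generation Hoveyda–Grubbs catalyst RuCl2(=CH-C6H4-2-OiPr)(H2IMes) (3 mol %), CH2Cl2, 40 °C
Reagents that add atoms: (E)-but-2-enal, C/C=C/C=O
Why: Olefin cross-metathesis of a terminal alkene with an electron-poor partner in excess; the E enal is expected and propene leaves as a gas.

Step 6
Reactants: 7 (2E,5R)-5-[(tert-butyldimethylsilyl)oxy]-7-[4-(methoxymethoxy)phenyl]hept-2-enal; 8 4-hydroxy-6-methyl-2H-pyran-2-one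
Product: 10 (4S)-2-hydroxy-7-methyl-4-substituted 3,4-dihydropyrano[4,3-b]pyran-5-one (lactol as both anomers), via open-chain aldehyde 9 (not isolated)
Conditions: (R)-2-{bis[3,5-bis(trifluoromethyl)phenyl][(trimethylsilyl)oxy]methyl}pyrrolidine (20 mol %), PhCO2H (20 mol %), CH2Cl2, 0 °C → rt
Reagents that add atoms: none
Why: Iminium-catalysed Michael addition of C3 of the hydroxypyranone to the enal followed by hemiacetal formation, a known combination for 8. The (R)-configured diarylprolinol silyl ether covers one face of the s-trans iminium ion, so 8 adds to the Si face of the β-carbon and sets the later C4 as drawn. The remote silyloxy centre should have little influence.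

Step 7
Reactants: 10 lactol; 11 1-bromo-4-(methoxymethoxy)benzene
Product: 14 4-hydroxy-6-methyl-2-pyranone bearing the (3R,5R)-1-hydroxy-5-silyloxy-1,7-diarylheptan-3-yl chain at C3 (both C1 epimers), via arylmagnesium bromide 12 (not isolated), via bromomagnesium pyranolate 13 (not isolated)
Conditions: 11, Mg turnings, THF, 40 °C; then 10 (3.5 equiv of 12), THF, −20 → 0 °C; sat. aq. NH4Cl
Reagents that add atoms: none
Why: Grignard addition to a lactol; the first equivalent of 12 deprotonates 10, whose hemiacetal ring opens to the bromomagnesium pyranolate 13 carrying the free aldehyde (the anionic pyranone is protected against attack), and further 12 adds to the aldehyde carbonyl of 13. No control at the new carbinol is needed because step 14 ionises it.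

Step 8
Reactants: 14 hydroxypyranone carbinol
Product: 15 4-(methoxymethoxy)-2-pyranone with free benzylic hydroxyl (both C1 epimers)
Conditions: MOMCl (1.1 equiv), iPr2NEt (1.5 equiv), CH2Cl2, −20 → 0 °C
Reagents that add atoms: chloromethyl methyl ether, COCCl
Why: The hydroxypyranone is a vinylogous carboxylic acid, so the amine deprotonates it alone and the ambident anion should be alkylated mainly on O4 to keep the 2-pyranone. The neutral benzylic alcohol reacts more slowly at low temperature, and any 2-alkoxy-4-pyranone isomer should be separable.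

Step 9
Reactants: 15 4-(methoxymethoxy)-2-pyranone with free benzylic hydroxyl
Product: 16 bis-TBS 4-(methoxymethoxy)-6-methyl-2-pyranone (both C1 epimers)
Conditions: TBSCl, imidazole, DMAP (cat.), DMF, rt → 40 °C
Reagents that add atoms: tert-butylchlorodimethylsilane, CC(C)(C)[Si](C)(C)Cl
Why: Silylation with the chloride and imidazole avoids silyl triflates, which would attack the acetals. Both carbinol oxygens must be blocked robustly, because a free alkoxide could displace the acetal oxygen at pyranone C4 or open the lactone in steps 12 and 13.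

Step 10
Reactants: 17 (E)-3-(4-hydroxyphenyl)prop-2-enoic acid
Product: 18 (E)-3-(4-hydroxyphenyl)-N-methoxy-N-methylprop-2-enamide
Conditions: MeNH(OMe)·HCl, EDC·HCl, HOBt (0.2 equiv), iPr2NEt, CH2Cl2/DMF, 0 °C → rt
Reagents that add atoms: N,O-dimethylhydroxylamine hydrochloride, CNOC.Cl
Why: Carbodiimide amide coupling; the amine is far more nucleophilic than the phenol, so the Weinreb amide should form without phenol protection.

Step 11
Reactants: 18 (E)-3-(4-hydroxyphenyl)-N-methoxy-N-methylprop-2-enamide
Product: 19 (E)-N-methoxy-3-[4-(methoxymethoxy)phenyl]-N-methylprop-2-enamide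
Conditions: MOMCl, iPr2NEt, CH2Cl2, 0 °C → rt
Reagents that add atoms: chloromethyl methyl ether, COCCl
Why: Phenol alkylation with the chloromethyl ether and a hindered amine base.

Step 12
Reactants: 16 bis-TBS 4-(methoxymethoxy)-6-methyl-2-pyranone; 19 (E)-N-methoxy-3-[4-(methoxymethoxy)phenyl]-N-methylprop-2-enamide
Product: 20 3-alkyl-4-(methoxymethoxy)-6-(cinnamoylmethyl)-2-pyranone (both C1 epimers)
Conditions: LiN(SiMe3)2 (1.3 equiv), THF, −78 °C; then 19 (1.2 equiv), −78 → −30 °C; AcOH, −78 °C
Reagents that add atoms: none
Why: The 6-methyl group of a 4-alkoxy-2-pyranone is vinylogously acidic and is the only acidic C–H once C3 is substituted. Acylation of its lithium anion by a Weinreb amide stops at the chelated tetrahedral adduct, which prevents proton transfer to the more acidic product and over-addition.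

Step 13
Reactants: 20 3-alkyl-4-(methoxymethoxy)-6-(cinnamoylmethyl)-2-pyranone
Product: 22 2,6-dihydroxy-4-(methoxymethoxy)-3-alkylphenyl chalcone (both C1 epimers), via triketo ester 21 (not isolated)
Conditions: Mg(OMe)2 (8 equiv, freshly made from Mg in MeOH), MeOH, reflux, N2; then cold sat. aq. NH4Cl and citrate buffer (pH 5); crude product used at once
Reagents that add atoms: none
Why: Mg(OMe)2 first deprotonates the methylene between pyranone C6 and the ketone, then methoxide adds to the lactone carbonyl and the ring opens to the magnesium chelate of triketo ester 21, whose enol ether double bond keeps the ester and the diketone chain cis as they were in the ring. The carbanion of the only doubly activated methylene (the later C8) attacks the ester carbonyl in a 6-exo-trig Claisen (Dieckmann-type) closure that forms C8–C8a and ring A; methoxide leaves and enolisation gives arene 22. The closest known reaction is the Mg(OMe)2-mediated conversion of 4-methoxy-6-(2-oxoalkyl)-2-pyranones, cinnamoylmethyl cases included, into acylphloroglucinol monoethers. The atom map fixes the substitution pattern: the ester carbon becomes C8a–OH, the old ring oxygen becomes C7–OH, pyranone C4 with its acetal becomes C5, and the cinnamoyl group lands on C8. The step needs C-acylation in preference to aldol closure or O-acylation; magnesium chelation of the β-diketonate favours the Claisen mode, and the aldol alternative is closed because the ester α-carbon is fully substituted and locked in the enol ether. No stereocentre is formed, and the stereocentre on the C3 chain cannot epimerise because its hydrogen is only cross-conjugated to the ester. Both carbinol oxygens are silylated so that no internal alkoxide can displace the acetal oxygen at pyranone C4. The product is worked up cold near pH 5 and carried on directly, because a 2,6-dihydroxyaryl enone can close to a flavanone.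

Step 14
Reactants: 22 2,6-dihydroxy-4-(methoxymethoxy)-3-alkylphenyl chalcone
Product: 23 (2R,4R)-2,4-trans chroman with free C7 hydroxyl
Conditions: (±)-camphor-10-sulfonic acid (0.2 equiv), 4 Å MS, CH2Cl2, 0 °C → rt, until equilibrated
Reagents that add atoms: none
Why: Acid-catalysed SN1 cycloetherification. The 4-alkoxyphenyl-substituted benzylic silyl ether is the only C–O bond that can ionise, and of the oxygens ortho to C4a only the C8a hydroxyl is free (C5 carries the acetal, and the C7 hydroxyl cannot reach), so one six-membered ether forms. Closure is reversible, and C2 should settle as the 2,4-trans isomer because peri strain with the C5 substituent keeps the C4 chain pseudoaxial while the C2 aryl group stays equatorial; both C1 epimers of 22 converge on 23.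

Step 15
Reactants: 23 (2R,4R)-2,4-trans chroman with free C7 hydroxyl
Product: 24 7-methoxy chroman with four MOM ethers and one TBS ether
Conditions: MeI (5 equiv), K2CO3 (3 equiv), DMF, rt
Reagents that add atoms: iodomethane, CI
Why: O-methylation of the only free phenol; it is hydrogen-bonded to the ketone and therefore slow, hence the polar solvent and excess MeI. Any flavanone formed by oxa-Michael addition of this phenoxide reopens under the basic conditions and is drained by methylation.

Step 16
Reactants: 24 7-methoxy chroman with four MOM ethers and one TBS ether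
Product: 26 (E)-1-[(2R,4S)-5-hydroxy-4-[(2R)-2-hydroxy-4-(4-hydroxyphenyl)butyl]-2-(4-hydroxyphenyl)-7-methoxy-3,4-dihydro-2H-chromen-8-yl]-3-(4-hydroxyphenyl)prop-2-en-1-one, via tetrakis(trimethylsilyl) ether 25 (not isolated)
Conditions: TMSOTf (8 equiv), 2,2'-bipyridyl (12 equiv), CH2Cl2, 0 °C → rt; then HF·pyridine, pyridine, THF, 0 °C → rt
Reagents that add atoms: none
Why: Silyl triflate/2,2'-bipyridyl cleavage turns aryl methoxymethyl ethers into aryl silyl ethers without free protic acid, which spares the ionisable C2–O1 bond. Fluoride then removes the trimethylsilyl groups and the secondary silyl ether, and the product cannot close to a flavanone because neither position ortho to the ketone carries a free hydroxyl.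

## Compound list

1 | 3-(4-hydroxyphenyl)propan-1-ol | OCCCc1ccc(O)cc1 | starting material
2 | 3-[4-(methoxymethoxy)phenyl]propan-1-ol | OCCCc1ccc(OCOC)cc1 | intermediate
3 | 3-[4-(methoxymethoxy)phenyl]propanal | O=CCCc1ccc(OCOC)cc1 | intermediate
4 | tributyl{[(3R)-1-[4-(methoxymethoxy)phenyl]hex-5-en-3-yl]oxy}stannane (not isolated) | C=CC[C@H](O[Sn](CCCC)(CCCC)CCCC)CCc1ccc(OCOC)cc1 | intermediate
5 | (3R)-1-[4-(methoxymethoxy)phenyl]hex-5-en-3-ol | C=CC[C@H](O)CCc1ccc(OCOC)cc1 | intermediate
6 | tert-butyl{[(3R)-1-[4-(methoxymethoxy)phenyl]hex-5-en-3-yl]oxy}dimethylsilane | C=CC[C@H](O[Si](C)(C)C(C)(C)C)CCc1ccc(OCOC)cc1 | intermediate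
7 | (2E,5R)-5-[(tert-butyldimethylsilyl)oxy]-7-[4-(methoxymethoxy)phenyl]hept-2-enal | O=C/C=C/C[C@H](O[Si](C)(C)C(C)(C)C)CCc1ccc(OCOC)cc1 | intermediate
8 | 4-hydroxy-6-methyl-2H-pyran-2-one | CC1=CC(O)=CC(=O)O1 | starting material
9 | (3S,5R)-5-[(tert-butyldimethylsilyl)oxy]-3-(4-hydroxy-6-methyl-2-oxo-2H-pyran-3-yl)-7-[4-(methoxymethoxy)phenyl]heptanal (not isolated) | O=CC[C@H](C[C@H](O[Si](C)(C)C(C)(C)C)CCc1ccc(OCOC)cc1)C1=C(O)C=C(C)OC1=O | intermediate
10 | (4S)-4-{(2R)-2-[(tert-butyldimethylsilyl)oxy]-4-[4-(methoxymethoxy)phenyl]butyl}-2-hydroxy-7-methyl-3,4-dihydro-2H,5H-pyrano[4,3-b]pyran-5-one (both anomers) | OC1C[C@H](C[C@H](O[Si](C)(C)C(C)(C)C)CCc2ccc(OCOC)cc2)C2=C(O1)C=C(C)OC2=O | intermediate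
11 | 1-bromo-4-(methoxymethoxy)benzene | COCOc1ccc(Br)cc1 | starting material
12 | [4-(methoxymethoxy)phenyl]magnesium bromide (not isolated) | COCOc1ccc([Mg]Br)cc1 | intermediate
13 | bromomagnesium 3-{(3S,5R)-5-[(tert-butyldimethylsilyl)oxy]-7-[4-(methoxymethoxy)phenyl]-1-oxoheptan-3-yl}-6-methyl-2-oxo-2H-pyran-4-olate (not isolated) | O=CC[C@H](C[C@H](O[Si](C)(C)C(C)(C)C)CCc1ccc(OCOC)cc1)C1=C(O[Mg]Br)C=C(C)OC1=O | intermediate
14 | 3-{(3R,5R)-5-[(tert-butyldimethylsilyl)oxy]-1-hydroxy-1,7-bis[4-(methoxymethoxy)phenyl]heptan-3-yl}-4-hydroxy-6-methyl-2H-pyran-2-one (both C1 epimers) | CC1=CC(O)=C([C@H](CC(O)c2ccc(OCOC)cc2)C[C@H](O[Si](C)(C)C(C)(C)C)CCc2ccc(OCOC)cc2)C(=O)O1 | intermediate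
15 | 3-{(3R,5R)-5-[(tert-butyldimethylsilyl)oxy]-1-hydroxy-1,7-bis[4-(methoxymethoxy)phenyl]heptan-3-yl}-4-(methoxymethoxy)-6-methyl-2H-pyran-2-one (both C1 epimers) | CC1=CC(OCOC)=C([C@H](CC(O)c2ccc(OCOC)cc2)C[C@H](O[Si](C)(C)C(C)(C)C)CCc2ccc(OCOC)cc2)C(=O)O1 | intermediate
16 | 3-{(3S,5R)-1,5-bis[(tert-butyldimethylsilyl)oxy]-1,7-bis[4-(methoxymethoxy)phenyl]heptan-3-yl}-4-(methoxymethoxy)-6-methyl-2H-pyran-2-one (both C1 epimers) | CC1=CC(OCOC)=C([C@H](CC(O[Si](C)(C)C(C)(C)C)c2ccc(OCOC)cc2)C[C@H](O[Si](C)(C)C(C)(C)C)CCc2ccc(OCOC)cc2)C(=O)O1 | intermediate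
17 | (E)-3-(4-hydroxyphenyl)prop-2-enoic acid (4-coumaric acid) | OC(=O)/C=C/c1ccc(O)cc1 | starting material
18 | (E)-3-(4-hydroxyphenyl)-N-methoxy-N-methylprop-2-enamide | CON(C)C(=O)/C=C/c1ccc(O)cc1 | intermediate
19 | (E)-N-methoxy-3-[4-(methoxymethoxy)phenyl]-N-methylprop-2-enamide | CON(C)C(=O)/C=C/c1ccc(OCOC)cc1 | intermediate
20 | 3-{(3S,5R)-1,5-bis[(tert-butyldimethylsilyl)oxy]-1,7-bis[4-(methoxymethoxy)phenyl]heptan-3-yl}-4-(methoxymethoxy)-6-{(E)-4-[4-(methoxymethoxy)phenyl]-2-oxobut-3-en-1-yl}-2H-pyran-2-one (both C1 epimers) | O=C1OC(CC(=O)/C=C/c2ccc(OCOC)cc2)=CC(OCOC)=C1[C@H](CC(O[Si](C)(C)C(C)(C)C)c1ccc(OCOC)cc1)C[C@H](O[Si](C)(C)C(C)(C)C)CCc1ccc(OCOC)cc1 | intermediate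
21 | methyl (2E,8E)-2-{(3S,5R)-1,5-bis[(tert-butyldimethylsilyl)oxy]-1,7-bis[4-(methoxymethoxy)phenyl]heptan-3-yl}-3-(methoxymethoxy)-9-[4-(methoxymethoxy)phenyl]-5,7-dioxonona-2,8-dienoate (not isolated; both C1 epimers) | COC(=O)/C([C@H](CC(O[Si](C)(C)C(C)(C)C)c1ccc(OCOC)cc1)C[C@H](O[Si](C)(C)C(C)(C)C)CCc1ccc(OCOC)cc1)=C(/OCOC)CC(=O)CC(=O)/C=C/c1ccc(OCOC)cc1 | intermediate
22 | (E)-1-{3-[(3S,5R)-1,5-bis[(tert-butyldimethylsilyl)oxy]-1,7-bis[4-(methoxymethoxy)phenyl]heptan-3-yl]-2,6-dihydroxy-4-(methoxymethoxy)phenyl}-3-[4-(methoxymethoxy)phenyl]prop-2-en-1-one (both C1 epimers) | O=C(/C=C/c1ccc(OCOC)cc1)c1c(O)cc(OCOC)c(c1O)[C@H](CC(O[Si](C)(C)C(C)(C)C)c1ccc(OCOC)cc1)C[C@H](O[Si](C)(C)C(C)(C)C)CCc1ccc(OCOC)cc1 | intermediate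
23 | (E)-1-[(2R,4R)-4-{(2R)-2-[(tert-butyldimethylsilyl)oxy]-4-[4-(methoxymethoxy)phenyl]butyl}-7-hydroxy-5-(methoxymethoxy)-2-[4-(methoxymethoxy)phenyl]-3,4-dihydro-2H-chromen-8-yl]-3-[4-(methoxymethoxy)phenyl]prop-2-en-1-one | Oc1cc(OCOC)c2c(c1C(=O)/C=C/c1ccc(OCOC)cc1)O[C@@H](c1ccc(OCOC)cc1)C[C@@H]2C[C@H](O[Si](C)(C)C(C)(C)C)CCc1ccc(OCOC)cc1 | intermediate
24 | (E)-1-[(2R,4R)-4-{(2R)-2-[(tert-butyldimethylsilyl)oxy]-4-[4-(methoxymethoxy)phenyl]butyl}-7-methoxy-5-(methoxymethoxy)-2-[4-(methoxymethoxy)phenyl]-3,4-dihydro-2H-chromen-8-yl]-3-[4-(methoxymethoxy)phenyl]prop-2-en-1-one | COc1cc(OCOC)c2c(c1C(=O)/C=C/c1ccc(OCOC)cc1)O[C@@H](c1ccc(OCOC)cc1)C[C@@H]2C[C@H](O[Si](C)(C)C(C)(C)C)CCc1ccc(OCOC)cc1 | intermediate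
25 | analogue of 24 in which the four aryl methoxymethyl ethers are trimethylsilyl ethers, (2R,4R,2''R) (not isolated) | COc1cc(O[Si](C)(C)C)c2c(c1C(=O)/C=C/c1ccc(O[Si](C)(C)C)cc1)O[C@@H](c1ccc(O[Si](C)(C)C)cc1)C[C@@H]2C[C@H](O[Si](C)(C)C(C)(C)C)CCc1ccc(O[Si](C)(C)C)cc1 | intermediate
26 | (E)-1-[(2R,4S)-5-hydroxy-4-[(2R)-2-hydroxy-4-(4-hydroxyphenyl)butyl]-2-(4-hydroxyphenyl)-7-methoxy-3,4-dihydro-2H-chromen-8-yl]-3-(4-hydroxyphenyl)prop-2-en-1-one | COc1cc(O)c2c(c1C(=O)/C=C/c1ccc(O)cc1)O[C@@H](c1ccc(O)cc1)C[C@@H]2C[C@H](O)CCc1ccc(O)cc1 | target

The change of the C4 descriptor between S and R along the route (R in 14, 15 and 23–25, S elsewhere) reflects only the priority of the oxygen substituents; the spatial arrangement is the same throughout.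

## Step count and least certain steps

Total: 16 steps. Longest linear sequence: 14 steps (steps 1–9 and 12–16); steps 10–11 make the acyl donor in parallel.

**Step 13 (key step).** Three processes can divert it.
- Methoxide may displace the methoxymethoxy group at pyranone C4 (or at the β-carbon of the open enol ether) by addition–elimination, which would leave a methyl ether at C5.
- Lactone opening may be slow, because the side-chain enolate makes the pyranone electron-rich and the branched C3 substituent shields the carbonyl.
- The 2,6-dihydroxyaryl enone product may close to a flavanone during work-up.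

Fallback: separate lactone opening from the Claisen closure. Setting out from 16, which has no enolisable side chain and should open under much milder conditions (Mg(OMe)2, MeOH, rt), gives the ring-opened keto ester F1. Double deprotonation of F1 with LiN(iPr)2 and acylation of the terminal carbon with 19 gives triketo ester 21. Closing 21 with a non-nucleophilic base (LiN(SiMe3)2 or NaH in THF) avoids hot methoxide and returns to the route at 22.

**Step 14.** The benzylic silyl ether may ionise too slowly relative to loss of acetal or silyl groups elsewhere. The acetal oxygen at C5 might take part in capture of the cation with loss of its methoxymethyl group. Equilibration to the trans ring may also be incomplete. Fallback: use a benzylic methyl ether as the leaving group, which ionises under the same mild acid without any Si–O chemistry. Setting out from 15, methylation (MeI, Ag2O) gives methyl ether F2. Acylation as in step 12 gives pyranone F3 and ring closure as in step 13 gives chalcone F4, which with camphorsulfonic acid loses methanol and returns to the route at 23.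

**Step 12.** The delocalised pyranone anion may add in conjugate fashion to the cinnamoyl acceptor, or be quenched by proton transfer. Fallback: an aldol–oxidation sequence. Reduction of 19 with iBu2AlH gives (E)-3-[4-(methoxymethoxy)phenyl]prop-2-enal F5. The lithium anion of 16 adds 1,2 to F5 to give allylic alcohol F6, and oxidation with MnO2 (or Dess–Martin periodinane) returns to the route at 20.

**Step 8.** The wrong oxygen may be alkylated: the benzylic hydroxyl, or the lactone carbonyl oxygen to give a 2-alkoxy-4-pyranone. Fallback: reverse the order of protection and arylation. Setting out from lactol 10, which reacts with MOMCl and iPr2NEt through its open hydroxypyranone form, gives the O4-protected aldehyde F7 with no second hydroxyl present. Addition of 12 at −78 °C, where the aldehyde reacts much faster than the neutral pyranone, returns to the route at 15.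

**Step 16.** The C2–O1 bond may ionise under the silyl triflate, leading to epimerisation or, once the C2'' oxygen is free, to capture of C2 by the side chain to give a tetrahydropyran isomer. Fallback: cleave in two separate stages. Setting out from 24, the aryl acetals are removed with a solid protic acid (NaHSO4 on silica, CH2Cl2, rt) while the side-chain silyl ether is kept, so that any ionised C2 can only re-close to the trans chroman; this gives the tetraphenol silyl ether F8. Buffered fluoride (Bu4NF, AcOH, THF), under which nothing ionises, then gives 26.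

## Further compounds

F1 | step 13 | methyl (2E)-2-{(3S,5R)-1,5-bis[(tert-butyldimethylsilyl)oxy]-1,7-bis[4-(methoxymethoxy)phenyl]heptan-3-yl}-3-(methoxymethoxy)-5-oxohex-2-enoate (both C1 epimers) | COC(=O)/C([C@H](CC(O[Si](C)(C)C(C)(C)C)c1ccc(OCOC)cc1)C[C@H](O[Si](C)(C)C(C)(C)C)CCc1ccc(OCOC)cc1)=C(/OCOC)CC(C)=O
F2 | step 14 | 3-{(3R,5R)-5-[(tert-butyldimethylsilyl)oxy]-1-methoxy-1,7-bis[4-(methoxymethoxy)phenyl]heptan-3-yl}-4-(methoxymethoxy)-6-methyl-2H-pyran-2-one (both C1 epimers) | CC1=CC(OCOC)=C([C@H](CC(OC)c2ccc(OCOC)cc2)C[C@H](O[Si](C)(C)C(C)(C)C)CCc2ccc(OCOC)cc2)C(=O)O1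
F3 | step 14 | 3-{(3R,5R)-5-[(tert-butyldimethylsilyl)oxy]-1-methoxy-1,7-bis[4-(methoxymethoxy)phenyl]heptan-3-yl}-4-(methoxymethoxy)-6-{(E)-4-[4-(methoxymethoxy)phenyl]-2-oxobut-3-en-1-yl}-2H-pyran-2-one (both C1 epimers) | O=C1OC(CC(=O)/C=C/c2ccc(OCOC)cc2)=CC(OCOC)=C1[C@H](CC(OC)c1ccc(OCOC)cc1)C[C@H](O[Si](C)(C)C(C)(C)C)CCc1ccc(OCOC)cc1
F4 | step 14 | (E)-1-{3-[(3R,5R)-5-[(tert-butyldimethylsilyl)oxy]-1-methoxy-1,7-bis[4-(methoxymethoxy)phenyl]heptan-3-yl]-2,6-dihydroxy-4-(methoxymethoxy)phenyl}-3-[4-(methoxymethoxy)phenyl]prop-2-en-1-one (both C1 epimers) | O=C(/C=C/c1ccc(OCOC)cc1)c1c(O)cc(OCOC)c(c1O)[C@H](CC(OC)c1ccc(OCOC)cc1)C[C@H](O[Si](C)(C)C(C)(C)C)CCc1ccc(OCOC)cc1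
F5 | step 12 | (E)-3-[4-(methoxymethoxy)phenyl]prop-2-enal | O=C/C=C/c1ccc(OCOC)cc1
F6 | step 12 | 3-{(3S,5R)-1,5-bis[(tert-butyldimethylsilyl)oxy]-1,7-bis[4-(methoxymethoxy)phenyl]heptan-3-yl}-6-{(E)-2-hydroxy-4-[4-(methoxymethoxy)phenyl]but-3-en-1-yl}-4-(methoxymethoxy)-2H-pyran-2-one (carbinol epimers) | O=C1OC(CC(O)/C=C/c2ccc(OCOC)cc2)=CC(OCOC)=C1[C@H](CC(O[Si](C)(C)C(C)(C)C)c1ccc(OCOC)cc1)C[C@H](O[Si](C)(C)C(C)(C)C)CCc1ccc(OCOC)cc1
F7 | step 8 | (3S,5R)-5-[(tert-butyldimethylsilyl)oxy]-3-[4-(methoxymethoxy)-6-methyl-2-oxo-2H-pyran-3-yl]-7-[4-(methoxymethoxy)phenyl]heptanal | O=CC[C@H](C[C@H](O[Si](C)(C)C(C)(C)C)CCc1ccc(OCOC)cc1)C1=C(OCOC)C=C(C)OC1=O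
F8 | step 16 | (E)-1-[(2R,4R)-4-{(2R)-2-[(tert-butyldimethylsilyl)oxy]-4-(4-hydroxyphenyl)butyl}-5-hydroxy-2-(4-hydroxyphenyl)-7-methoxy-3,4-dihydro-2H-chromen-8-yl]-3-(4-hydroxyphenyl)prop-2-en-1-one | COc1cc(O)c2c(c1C(=O)/C=C/c1ccc(O)cc1)O[C@@H](c1ccc(O)cc1)C[C@@H]2C[C@H](O[Si](C)(C)C(C)(C)C)CCc1ccc(O)cc1
A1 | alternative 1 | (4S)-4-{(E)-4-[4-(benzyloxy)phenyl]-2-oxobut-3-en-1-yl}-5-hydroxy-7-methoxy-3,4-dihydro-2H-chromen-2-one | COc1cc(O)c2c(c1)OC(=O)C[C@@H]2CC(=O)/C=C/c1ccc(OCc3ccccc3)cc1
A2 | alternative 2 | (2R,4R)-configured target skeleton with its four phenols as triisopropylsilyl ethers and its carbinol as the tert-butyldimethylsilyl ether | COc1cc(O[Si](C(C)C)(C(C)C)C(C)C)c2c(c1C(=O)/C=C/c1ccc(O[Si](C(C)C)(C(C)C)C(C)C)cc1)O[C@@H](c1ccc(O[Si](C(C)C)(C(C)C)C(C)C)cc1)C[C@@H]2C[C@H](O[Si](C)(C)C(C)(C)C)CCc1ccc(O[Si](C(C)C)(C(C)C)C(C)C)cc1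
A3 | alternative 3 | (2R,4R)-4-{(2R)-2-[(tert-butyldimethylsilyl)oxy]-4-{4-[(triisopropylsilyl)oxy]phenyl}butyl}-7-methoxy-2-{4-[(triisopropylsilyl)oxy]phenyl}-3,4-dihydro-2H-chromen-5-ol | COc1cc(O)c2c(c1)O[C@@H](c1ccc(O[Si](C(C)C)(C(C)C)C(C)C)cc1)C[C@@H]2C[C@H](O[Si](C)(C)C(C)(C)C)CCc1ccc(O[Si](C(C)C)(C(C)C)C(C)C)cc1
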